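Which flask, theta or alpha, ends after 2.0 d with the longer chains, and how long are they on average?

| flask | free monomer | initiator | remark | time |
|---|---|---|---|---|
| north | 0.041 M (fed, over 15 min) | 1 mM | run made earlier; the fed solution adds 0.10 times the starting volume |  |
| south | 0.068 M (fed, over 15 min) | 1 mM | run made earlier; the fed solution adds 0.10 times the starting volume |  |
| south-west | 0.067 M (fed, over 15 min) | 1 mM | run made earlier; the fed solution adds 0.10 times the starting volume |  |
| theta | 0.050 M (fed, over 15 min) | 1.0 mM | the fed solution adds 0.10 times the starting volume | 2.0 d |
| alpha | 0.080 M (fed, over 15 min) | 1.0 mM | the fed solution adds 0.10 times the starting volume | 2.0 d |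

| run | time / h | monomer in chains / % |
|---|---|---|
| north | 4.00 | 28.6 |
| north | 12.0 | 67.4 |
| north | 20.0 | 80.0 |
| north | 30.0 | 83.7 |
| north | 50.0 | 80.6 |
| south | 10.0 | 70.2 |
| south | 20.0 | 89.0 |
| south | 30.0 | 87.9 |
| south | 40.0 | 87.8 |
| south | 50.0 | 90.0 |
| south-west | 4.00 | 35.1 |
| south-west | 12.0 | 75.2 |
| south-west | 20.0 | 86.6 |
| south-west | 30.0 | 88.7 |
| south-west | 50.0 | 88.9 |

(standard deviation of a reading: 1 percentage point)

1. which of the two ends with the longer chains by the average number of monomer units in a chain (chains begun, living or dead) ("neither" if they lie within 10%) (theta / alpha / neither)
2. average number of monomer units in a chain (chains begun, living or dead) at the end, theta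
3. average number of monomer units in a chain (chains begun, living or dead) at the end, alpha

- charges are per starting volume, the dose included; the dosed solution carries all of it
- the average divides the monomer in chains by the number of chains begun, living and dead together
- steps that have been proposed: free monomer + initiator -> living end + monomer in chains; free monomer + living end -> monomer in chains + living end; monomer in chains + living end -> free monomer + living end; free monomer -> decomposition product
- the earlier runs do not show the number of chains; that part of a forecast is a guess

South-west levels at 88.9% of a charge diluted to 60.9 mM, which leaves 6.76 mM free. I call this the floor: the free-monomer concentration at which addition to living ends and loss from them balance, the equilibrium monomer concentration. North, charged with less, leaves 6.08 mM at its reading of 83.7%, so across these two runs I read the floor as roughly independent of the charge, with a scatter of 1 percentage point on each reading.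

I draw theta's curve of monomer in chains from north, its nearest run. It leaves zero at north's early chord, 0.0715 h⁻¹ of the charge. Theta's charge dilutes to 45.5 mM, so the floor puts the level at 85.1%. The chord meets that level at a knee near 11.9 h. Between north's first two readings, its gap to 83.7% closes with a time constant of 6.57 h, against which the feed of 15 min is short. If that time constant holds for theta beyond the knee, theta's end time lies 5.49 time constants past it, with an estimated 0.411% of the gap open.

The runs do not count chains, so I guess one per initiator, 0.909 mM in the diluted flask. Length is then the monomer above the floor over the chains: 42.6 for theta and 72.6 for alpha, so I expect alpha to be longer.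

The forecast says alpha, with 41.5 (37 to 50) for theta and 71.5 (65 to 84) for alpha, slightly under my figures, and adds: “Chain number is a guess, so the ranges lean upward”.

The flask gives alpha, with 42.9 for theta and 72.7 for alpha.

    free monomer + initiator → living end + monomer in chains (k = 13.0 M⁻¹ h⁻¹)
    free monomer + living end → monomer in chains + living end, rate k2*[living end]*[free monomer] (k = 200 M⁻¹ h⁻¹)
    monomer in chains + living end → free monomer + living end, rate k3*[living end] as long as [monomer in chains] is above zero (k = 1.20 h⁻¹)
    free monomer → decomposition product (k = 9.70 × 10⁻⁴ h⁻¹)

The main reason for alpha's length is its larger charge: with the difference in free monomer taken away, alpha gives 42.9 in place of 72.7. After 2.00 d theta and alpha hold 9.08 × 10⁻⁴ M and 9.09 × 10⁻⁴ M of living ends, while above my floor alpha has 66.0 mM to theta's 38.7 mM. In a neighbouring flask, alpha's recipe with 0.020 M of free monomer, my floor leaves 11.4 mM for 0.909 mM of chains, or 12.6 units; that neighbouring flask gives 13.1.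

All runs were computed on assumed constants; scatter was added.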